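**Plan**

- Retrosynthesis: pyrrole 10 is taken back one oxidation level to 1-pyrroline 9. Its N1=C5 bond is cut to amino aldehyde 7, stored as benzophenone imine 6. C2–C3 is cut (retro-Michael) to glycine imine 5 and (E)-docos-2-enal 4, and the C3=C4 alkene of 4 is cut (retro-Wittig) to icosanal 2, made from icosan-1-ol 1.
- Enabling feature: ring atoms N1, C2 (bearing CO2Me), C3, C4 and C5 form the backbone of a 3-alkylglutamate 5-semialdehyde. An amine on C2 and an aldehyde at C5 therefore close the single ring by condensation.
- Forward order: C20 aldehyde, then C22 enal (chain complete), then the glycine unit joined at C3, then the only ring closed at N1–C5, then aromatisation.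
- Stereochemistry: the target has no stereocentre. C2 and C3 arise uncontrolled in step 3 and are erased in step 5. Assumption: compounds 6–9 are carried as racemic diastereomer mixtures without separation.

Key step: step 4

**Route**

Step 1
Reactants: 1 icosan-1-ol
Product: 2 icosanal
Conditions: TEMPO (10 mol%), PhI(OAc)2 (1.1 equiv), CH2Cl2, 25–35 °C
Reagents that add atoms: none
Why: Oxoammonium-catalysed alcohol oxidation (TEMPO with a trivalent iodine terminal oxidant) should take an unhindered primary alcohol to the aldehyde and stop there in the absence of water.

Step 2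
Reactants: 2 icosanal; 3 (triphenylphosphoranylidene)acetaldehyde
Product: 4 (E)-docos-2-enal
Conditions: 3 (1.1 equiv), toluene, 80 °C
Reagents that add atoms: none
Why: Wittig olefination with the stabilised formylmethylene ylide is E-selective, and the conjugated enal formed is less electrophilic than the saturated aldehyde 2, which should limit a second olefination.

Step 3
Reactants: 4 (E)-docos-2-enal; 5 methyl N-(diphenylmethylene)glycinate
Product: 6 methyl 2-[(diphenylmethylidene)amino]-3-(2-oxoethyl)docosanoate (racemic syn/anti mixture)
Conditions: 5 (1.2 equiv), Cs2CO3 (20 mol%), n-Bu4NBr (10 mol%), CH2Cl2, 0 °C, slow addition of 4, then rt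
Reagents that add atoms: none
Why: Michael addition, in which the carbonate/ammonium pair generates catalytically the soft, doubly stabilised 2-azaallyl anion of 5 that attacks the β-carbon of the enal (any 1,2-aldol adduct being reversible under these conditions); the C2 and C3 stereocentres form without control, which is acceptable because both become sp2 in step 5.

Step 4
Reactants: 6 methyl 2-[(diphenylmethylidene)amino]-3-(2-oxoethyl)docosanoate
Product: 9 methyl 3-nonadecyl-3,4-dihydro-2H-pyrrole-2-carboxylate, via amino aldehyde 7 (not isolated), via cyclic hemiaminal 8 (not isolated)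
Conditions: 1 M aq HCl (1.2 equiv), THF, 0 °C to rt; then sat. aq NaHCO3 to pH 8
Reagents that add atoms: none
Why: Dilute acid hydrolyses the diaryl ketimine, releasing benzophenone and giving amino aldehyde 7 as its ammonium salt while the methyl ester stays intact. On neutralisation the free amine on C2 attacks the aldehyde carbon C5 in a 5-exo-trig closure to hemiaminal 8, which loses water to give the cyclic aldimine 9 with the new N1=C5 bond. The closest known reaction type is the hydrolysis–cyclocondensation of glycine Schiff-base Michael adducts to 1-pyrrolines, the laboratory counterpart of the spontaneous cyclisation of glutamate 5-semialdehyde to 1-pyrroline-5-carboxylate. No lasting stereocentre is created, since C5 ends sp2 and C2/C3 are carried as the mixture from step 3. The selectivity needed is intramolecular imine formation over intermolecular condensation or aldol reaction of the amino aldehyde. It is secured by the three-carbon spacing between the nitrogen and the aldehyde carbon, which makes five-membered closure kinetically dominant, and by moderate dilution and freeing the amine only at the neutralisation stage.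

Step 5
Reactants: 9 methyl 3-nonadecyl-3,4-dihydro-2H-pyrrole-2-carboxylate
Product: 10 methyl 3-nonadecyl-1H-pyrrole-2-carboxylate
Conditions: DDQ (1.1 equiv), toluene, 0 °C to rt, on freshly prepared 9
Reagents that add atoms: none
Why: Quinone dehydrogenation, a reaction type established for 3,4-dihydro-2H-pyrrole-2-carboxylates, in which DDQ removes a hydride from the ring and the cation loses a proton; the gain of pyrrole aromaticity should drive the two-electron oxidation and remove the C2 and C3 stereocentres.

**Compound list**

1 | icosan-1-ol | CCCCCCCCCCCCCCCCCCCCO | starting material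
2 | icosanal | CCCCCCCCCCCCCCCCCCCC=O | intermediate
3 | (triphenylphosphoranylidene)acetaldehyde | O=CC=P(c1ccccc1)(c1ccccc1)c1ccccc1 | starting material
4 | (E)-docos-2-enal | CCCCCCCCCCCCCCCCCCC/C=C/C=O | intermediate
5 | methyl N-(diphenylmethylene)glycinate | COC(=O)CN=C(c1ccccc1)c1ccccc1 | starting material
6 | methyl 2-[(diphenylmethylidene)amino]-3-(2-oxoethyl)docosanoate (racemic, mixture of C2/C3 diastereomers) | CCCCCCCCCCCCCCCCCCCC(CC=O)C(N=C(c1ccccc1)c1ccccc1)C(=O)OC | intermediate
7 | methyl 2-amino-3-(2-oxoethyl)docosanoate (racemic, mixture of diastereomers; not isolated) | CCCCCCCCCCCCCCCCCCCC(CC=O)C(N)C(=O)OC | intermediate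
8 | methyl 5-hydroxy-3-nonadecylpyrrolidine-2-carboxylate (racemic, mixture of diastereomers; not isolated) | CCCCCCCCCCCCCCCCCCCC1CC(O)NC1C(=O)OC | intermediate
9 | methyl 3-nonadecyl-3,4-dihydro-2H-pyrrole-2-carboxylate (racemic, cis/trans mixture) | CCCCCCCCCCCCCCCCCCCC1CC=NC1C(=O)OC | intermediate
10 | methyl 3-nonadecyl-1H-pyrrole-2-carboxylate (achiral) | CCCCCCCCCCCCCCCCCCCc1cc[nH]c1C(=O)OC | target

**Step count**

Total: 5 steps. Longest linear sequence: 5 steps (1 → 2 → 4 → 6 → 9 → 10).

**Steps most likely to fail**

1. Step 3 (conjugate addition). The azaallyl anion may attack the aldehyde carbonyl instead of the β-carbon. The base may also deprotonate the enal at its γ-position and start self-condensation, or the adduct may add to a second enal, so the 1,4-adduct is eroded.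
Fallback, from 2 and 5, returning at 6: the acceptor is moved to the thioester oxidation level, where no 1,2-pathway or enolisable aldehyde exists.
   - Doebner–Knoevenagel condensation of icosanal 2 with malonic acid (pyridine, cat. piperidine, 90 °C) should give (E)-docos-2-enoic acid F1.
   - Steglich coupling with ethanethiol (DCC, cat. DMAP, CH2Cl2, 0 °C) should give S-ethyl (E)-docos-2-enethioate F2.
   - Glycine imine 5 is added under the same carbonate/phase-transfer conditions to give methyl 2-[(diphenylmethylidene)amino]-3-[2-(ethylsulfanyl)-2-oxoethyl]docosanoate F3.
   - Fukuyama reduction (Et3SiH, palladium on carbon, acetone, rt) converts the thioester into the aldehyde in the presence of the methyl ester and rejoins the route at 6.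

2. Step 5 (dehydrogenation). Hydride abstraction from the aldimine may be slow enough that the pyrroline oligomerises first. The oxidant may also go on to attack the chain methylene next to the newly formed pyrrole.
Fallback, from 9, returning at 10: the oxidation is replaced by a sulfonylation–elimination sequence in which the sulfonyl group acts as an internal oxidant.
   - Treating 9 with TsCl, Et3N and cat. DMAP in CH2Cl2 should give an N-sulfonyliminium ion that loses the C4 proton, forming methyl 1-(4-methylbenzenesulfonyl)-3-nonadecyl-2,3-dihydro-1H-pyrrole-2-carboxylate F4.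
   - DBU in toluene at 80 °C then removes the acidic C2 proton and expels p-toluenesulfinate from nitrogen; tautomerisation delivers 10 without any external oxidant touching the pyrrole.

3. Step 2 (formyl Wittig). The product enal may be olefinated a second time by the ylide, giving the dienal, which is hard to separate from 4.
Fallback, from 2, returning at 4: the two-carbon unit is introduced at the ester level and adjusted afterwards.
   - Horner–Wadsworth–Emmons reaction of 2 with triethyl phosphonoacetate (NaH, THF, 0 °C) should give ethyl (E)-docos-2-enoate F5.
   - Reduction with i-Bu2AlH (CH2Cl2, −78 °C) gives (E)-docos-2-en-1-ol F6.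
   - Allylic oxidation with MnO2 (CH2Cl2, rt) gives 4.

**Further compounds**

F1 | step 3 | (E)-docos-2-enoic acid | CCCCCCCCCCCCCCCCCCC/C=C/C(=O)O
F2 | step 3 | S-ethyl (E)-docos-2-enethioate | CCCCCCCCCCCCCCCCCCC/C=C/C(=O)SCC
F3 | step 3 | methyl 2-[(diphenylmethylidene)amino]-3-[2-(ethylsulfanyl)-2-oxoethyl]docosanoate (racemic, mixture of diastereomers) | CCCCCCCCCCCCCCCCCCCC(CC(=O)SCC)C(N=C(c1ccccc1)c1ccccc1)C(=O)OC
F4 | step 5 | methyl 1-(4-methylbenzenesulfonyl)-3-nonadecyl-2,3-dihydro-1H-pyrrole-2-carboxylate (racemic, cis/trans mixture) | CCCCCCCCCCCCCCCCCCCC1C=CN(S(=O)(=O)c2ccc(C)cc2)C1C(=O)OC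
F5 | step 2 | ethyl (E)-docos-2-enoate | CCCCCCCCCCCCCCCCCCC/C=C/C(=O)OCC
F6 | step 2 | (E)-docos-2-en-1-ol | CCCCCCCCCCCCCCCCCCC/C=C/CO
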